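Complex with two exchanged cannot pass 50.0% of the starting complex charged in the larch flask, because each such complex takes two incoming ligands and [incoming ligand] is less than twice [starting complex]. Incoming ligand is therefore the limiting reagent, and perfect pairing, with each ligand on a doubly exchanged complex, is the zero of the scale.

| flask | starting complex | incoming ligand | temperature | remark | time |
|---|---|---|---|---|---|
| larch | 0.42 M | 0.42 M | 0 °C | the very flask that is asked about, followed so far |  |
| birch | 0.42 M | 0.42 M | −5 °C | run made earlier |  |
| flask | 0.42 M | 0.420 M | 0 °C |  | 8.0 d |

| larch: time / h | larch: complex with two exchanged / % | birch: time / h | birch: complex with two exchanged / % |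
|---|---|---|---|
| 12.0 | 32.3 | 12.0 | 25.8 |
| 25.0 | 38.7 | 25.0 | 32.9 |
| 40.0 | 39.4 | 40.0 | 33.8 |
| 72.0 | 38.4 | 72.0 | 35.1 |
| 144 | 37.6 | 144 | 34.0 |

(scatter of a reading: 1 percentage point)

- blue: at 8.0 d add incoming ligand, 50.0% of the amount charged, then wait 15 d
- green: at 8.0 d raise the temperature by 20 K, then wait 15 d
- violet: at 8.0 d take out 90% of the complex with two exchanged then present, then wait 15 d
- ochre: change nothing and wait 15 d more

- complex with two exchanged taken out counts as made
- the numbers in the tables scatter by 1 percentage point (one standard deviation)
- additions bring no volume worth counting

- complex with two exchanged, in percent of the starting complex first charged, at 8.0 d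
- what to do for the largest gain in complex with two exchanged; "none" if nothing gains more than 2 percentage points (blue / green / violet / ochre / none)
- complex with two exchanged present, with what was taken out counted in, in percent of the starting complex first charged, after blue
- complex with two exchanged present, with what was taken out counted in, in percent of the starting complex first charged, after green

The ledger is kept for incoming ligand in the larch flask. The charges are equal, so a percent of the ligand is also a percent of the complex. From the second reading on, the larch readings average 38.5%, and this plateau books 77.0% of the ligand, two per complex. This reckoning supposes that the rest of the charged ligand is bound too, one per complex, so the second entry is 23.0% of the complex as complex with one exchanged. That leaves 38.5% of the complex unexchanged, and the books close.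

The carried quantity is the pairing shortfall, the cap minus the plateau, here 11 percentage points. It is half the singly booked entry and is read at 0 °C, with the temperature held there.

The reckoning for the flask follows. The reckoning puts the flask at 8.0 d on the plateau, at about 38.5%. Ochre and violet add no ligand to the ledger, so each should leave the count at 38.5%. Green adds none either, but it leaves the temperature at which the shortfall was read, so a count of 38.5% after green is a supposition that the ligand stays where it is booked. Blue raises the cap to 75.0%, and subtracting the same shortfall gives 64.0%, which makes blue the best option in this reckoning.

The forecast, which differs from this reckoning after green and after blue, gives 38.3%, blue, 56% after blue and 46.5% after green, on the ground that “The flat values from 25 h onward mean equilibrium, not a stalled reaction”.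

The flask gives 38.0% at 8.0 d, and the best option is blue, with 69.0% after blue and 38.0% after green. At 192 h free incoming ligand stands at 0% of its charge.

    starting complex + incoming ligand → leaving ligand + complex with one exchanged (k = 1.40 L mol⁻¹ h⁻¹, Ea = 51.0 kJ mol⁻¹)
    complex with one exchanged + incoming ligand → leaving ligand + complex with two exchanged (k = 0.990 L mol⁻¹ h⁻¹, Ea = 71.0 kJ mol⁻¹)
    complex with two exchanged + incoming ligand ⇌ leaving ligand + complex with three exchanged (K = 0.350, k = 0.660 L mol⁻¹ h⁻¹, Ea = 54.0 kJ mol⁻¹, ΔH = −25.0 kJ mol⁻¹)
    starting complex ⇌ dormant form (K = 2.30, k = 0.360 h⁻¹, Ea = 91.0 kJ mol⁻¹, ΔH = 2.00 kJ mol⁻¹)
    (constants at 0 °C)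

Measured against its cap, the flask after blue falls short by 6 points, which is less than the carried 11 points.

In the neighbour flask with 0.25 M of incoming ligand, the cap is 29.8%, and the shortfall brings the reckoning to 18.3%. The simulation gives 16.7%.

(The data come from a simulation with constants of no real substance; the scatter is artificial.)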